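**Retrosynthetic overview**
- Target ⇐ (4E)-alkene diester by a late peracid epoxidation of C4=C5; the angelate comes from the C8 ketone (CBS reduction, then acylation) and the acetate is carried through from the bicyclic stage.
- Ten-membered ring ⇐ ring-expanding Grob (Wharton) fragmentation of a cis-fused five/seven bicyclic 1,3-diol monotriflate. It cleaves the C4–C8 ring-fusion bond and gives C8=O and the E-alkene; the cis-1,10-oxirane is already in place.
- Bicycle ⇐ ring-closing metathesis (seven-membered ring), hydroxyl-directed epoxidation, C6 bromination/acetate inversion, C5 reduction.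
- Cyclopentanone ⇐ one-pot desymmetrising copper-catalysed 1,4-isopropylation / 1,2-methallylation of a 2,2-disubstituted cyclopent-4-ene-1,3-dione ⇐ 2-methylcyclopentane-1,3-dione + acrolein.
- Ring order: five-membered ring (purchased) → seven-membered ring → first oxirane → ten-membered ring → second oxirane.

Assumption: germacrane numbering (ring C1–C10, methyls on C4 and C10, isopropyl on C7) is used for the target and late intermediates; the SMILES is read as (1R,4S,5S,6R,7R,8S,10S) with a cis 1,10-oxirane, a trans 4,5-oxirane and a (Z)-2-methylbut-2-enoate (angelate), and step 4 is written for the phosphoramidite enantiomer that gives the drawn configuration.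

**Step 1**
Reactants: 1 2-methylcyclopentane-1,3-dione; 2 prop-2-enal (acrolein)
Product: 3 3-(1-methyl-2,5-dioxocyclopentyl)propanal
Conditions: H2O, 23 °C
Reagents that add atoms: none
Why: Michael addition of the acidic 1,3-dione to acrolein runs in water without added base and builds the quaternary carbon (future C4); no stereocentre is formed.

**Step 2**
Reactants: 3 3-(1-methyl-2,5-dioxocyclopentyl)propanal
Product: 4 2-(but-3-en-1-yl)-2-methylcyclopentane-1,3-dione
Conditions: Ph3PCH3Br, KN(SiMe3)2, THF, −78 to 0 °C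
Reagents that add atoms: methyltriphenylphosphonium bromide, C[P+](c1ccccc1)(c1ccccc1)c1ccccc1.[Br-]
Why: Wittig methylenation with one equivalent of ylide at low temperature takes the unhindered aldehyde in preference to the two ketones that flank the quaternary carbon; no stereocentre is formed.

**Step 3**
Reactants: 4 2-(but-3-en-1-yl)-2-methylcyclopentane-1,3-dione
Product: 5 2-(but-3-en-1-yl)-2-methylcyclopent-4-ene-1,3-dione
Conditions: 2-iodoxybenzoic acid (IBX), DMSO, 75 °C
Reagents that add atoms: none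
Why: IBX-mediated α,β-dehydrogenation of the ketone through its enol introduces the ring alkene conjugated to both carbonyls, the terminal alkene is inert to IBX, and no stereocentre is formed.

**Step 4**
Reactants: 5 2-(but-3-en-1-yl)-2-methylcyclopent-4-ene-1,3-dione; 6 diisopropylzinc; 7 (2-methylprop-2-en-1-yl)magnesium chloride
Product: 9 (2R,3S,4R)-2-(but-3-en-1-yl)-3-hydroxy-2-methyl-3-(2-methylprop-2-en-1-yl)-4-(propan-2-yl)cyclopentan-1-one, via isopropylzinc enolate 8 (not isolated)
Conditions: Cu(OTf)2 (2 mol %), phosphoramidite from BINOL and bis(1-phenylethyl)amine (4 mol %; Feringa's matched diastereomer, whichever enantiomer leads to the 2R,3S,4R product), PhMe, −40 °C; then 7, THF, −78 °C; aq NH4Cl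
Reagents that add atoms: none
Why: Proposed new method: a desymmetrising copper/phosphoramidite conjugate addition transfers isopropyl from zinc to one enantiotopic alkene carbon on the face anti to the butenyl arm (setting C4 and the quaternary C2), the resulting zinc enolate masks the distal carbonyl so that the methallyl Grignard can only add 1,2 to the remaining ketone, anti to the new isopropyl group and to the methyl group (setting the C3 carbinol with OH cis to both); the closest known reaction type is the copper-catalysed desymmetrising conjugate addition of dialkylzincs to 2,2-disubstituted cyclopent-4-ene-1,3-diones with enolate trapping, and what is new is the use of that enolate as an in-flask mask for a second, different carbon nucleophile at the other carbonyl.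

**Step 5**
Reactants: 9 (2R,3S,4R)-2-(but-3-en-1-yl)-3-hydroxy-2-methyl-3-(2-methylprop-2-en-1-yl)-4-(propan-2-yl)cyclopentan-1-one
Product: 10 (3R,3aS,8aR)-3a-hydroxy-5,8a-dimethyl-3-(propan-2-yl)-3,3a,4,7,8,8a-hexahydroazulen-1(2H)-one
Conditions: second-generation Grubbs catalyst RuCl2(=CHPh)(H2IMes)(PCy3) (5 mol %), CH2Cl2 (5 mM), 40 °C
Reagents that add atoms: none
Why: Ring-closing metathesis between the butenyl and methallyl arms, which sit cis on adjacent ring carbons, closes the cis-fused seven-membered ring with a trisubstituted alkene that is necessarily Z and releases ethene; no stereocentre is formed and the free alcohol and ketone are tolerated.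

**Step 6**
Reactants: 10 (3R,3aS,8aR)-3a-hydroxy-5,8a-dimethyl-3-(propan-2-yl)-3,3a,4,7,8,8a-hexahydroazulen-1(2H)-one
Product: 11 (3R,3aS,5S,6R,8aR)-5,6-epoxy-3a-hydroxy-5,8a-dimethyl-3-(propan-2-yl)octahydroazulen-1(2H)-one
Conditions: VO(acac)2 (5 mol %), t-BuOOH, CH2Cl2, 0 to 23 °C
Reagents that add atoms: tert-butyl hydroperoxide, CC(C)(C)OO
Why: Hydroxyl-directed epoxidation of the homoallylic tertiary alcohol delivers oxygen to the face of the seven-membered ring that carries the 3a-OH (also its convex face), which sets C5 (S) and C6 (R) and so fixes the cis-1,10-oxirane of the target on a rigid bicycle.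

**Step 7**
Reactants: 11 (3R,3aS,5S,6R,8aR)-5,6-epoxy-3a-hydroxy-5,8a-dimethyl-3-(propan-2-yl)octahydroazulen-1(2H)-one
Product: 13 (2S,3R,3aS,5S,6R,8aR)-2-bromo-5,6-epoxy-3a-hydroxy-5,8a-dimethyl-3-(propan-2-yl)octahydroazulen-1(2H)-one, via dilithium enolate alkoxide 12 (not isolated)
Conditions: LiN(SiMe3)2 (2.2 equiv), THF, −78 °C; NBS, −78 °C; aq NH4Cl
Reagents that add atoms: N-bromosuccinimide, O=C1CCC(=O)N1Br
Why: Enolate α-bromination: the ketone can enolise only towards C2 because C8a is quaternary, and NBS attacks the enolate anti to the adjacent isopropyl group, giving the trans (2S) bromide.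

**Step 8**
Reactants: 13 (2S,3R,3aS,5S,6R,8aR)-2-bromo-5,6-epoxy-3a-hydroxy-5,8a-dimethyl-3-(propan-2-yl)octahydroazulen-1(2H)-one
Product: 14 (2R,3S,3aS,5S,6R,8aR)-5,6-epoxy-3a-hydroxy-5,8a-dimethyl-1-oxo-3-(propan-2-yl)decahydroazulen-2-yl acetate
Conditions: CsOAc, DMF, 0 to 23 °C
Reagents that add atoms: cesium acetate, CC(=O)[O-].[Cs+]
Why: SN2 displacement of the carbonyl-activated α-bromide by acetate inverts C2 and places the acetoxy group cis to the isopropyl group as the target requires, while the weakly basic carboxylate leaves the oxirane and the tertiary alcohol untouched.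

**Step 9**
Reactants: 14 (2R,3S,3aS,5S,6R,8aR)-5,6-epoxy-3a-hydroxy-5,8a-dimethyl-1-oxo-3-(propan-2-yl)decahydroazulen-2-yl acetate
Product: 15 (1S,2R,3S,3aS,5S,6R,8aS)-5,6-epoxy-1,3a-dihydroxy-5,8a-dimethyl-3-(propan-2-yl)decahydroazulen-2-yl acetate
Conditions: NaBH4, MeOH/CH2Cl2, −78 to −40 °C
Reagents that add atoms: none
Why: Borohydride reduction in which hydride enters anti to both the α-acetoxy group and the angular 8a-methyl group (as in 17-keto steroids), so the new hydroxyl (1S) is cis to the acetate and to the methyl group, and the low temperature suppresses 1,2-acetyl migration.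

**Step 10**
Reactants: 15 (1S,2R,3S,3aS,5S,6R,8aS)-5,6-epoxy-1,3a-dihydroxy-5,8a-dimethyl-3-(propan-2-yl)decahydroazulen-2-yl acetate
Product: 17 (1R,4E,6S,7S,10S)-4,10-dimethyl-8-oxo-7-(propan-2-yl)-11-oxabicyclo[8.1.0]undec-4-en-6-yl acetate, via secondary triflate 16 (not isolated)
Conditions: Tf2O, pyridine, CH2Cl2, −78 to 0 °C
Reagents that add atoms: none
Why: Ring-expanding Grob (Wharton) fragmentation: the secondary alcohol is triflated selectively, its pseudo-equatorial C–OTf bond lies antiperiplanar to the ring-fusion bond and the tertiary hydroxyl pushes, so the five/seven bicycle opens to the ten-membered ring with C8 as ketone and the new trisubstituted alkene formed stereospecifically E because the triflate is cis to the angular methyl group; the acetate, isopropyl and oxirane stereocentres are untouched and pyridine is too weak a base to eliminate the β-acetoxy ketone.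

**Step 11**
Reactants: 17 (1R,4E,6S,7S,10S)-4,10-dimethyl-8-oxo-7-(propan-2-yl)-11-oxabicyclo[8.1.0]undec-4-en-6-yl acetate
Product: 18 (1R,4E,6S,7R,8S,10S)-8-hydroxy-4,10-dimethyl-7-(propan-2-yl)-11-oxabicyclo[8.1.0]undec-4-en-6-yl acetate
Conditions: (R)-2-methyl-CBS-oxazaborolidine (0.5 equiv), catecholborane, PhMe, −78 to −40 °C
Reagents that add atoms: none
Why: Corey–Bakshi–Shibata reduction under reagent control, with the α-branched C7 side as the large group, delivers hydride to the face that gives the 8S alcohol, and catecholborane at low temperature spares the oxirane, the alkene and the acetate.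

**Step 12**
Reactants: 18 (1R,4E,6S,7R,8S,10S)-8-hydroxy-4,10-dimethyl-7-(propan-2-yl)-11-oxabicyclo[8.1.0]undec-4-en-6-yl acetate; 19 (2Z)-2-methylbut-2-enoic acid (angelic acid)
Product: 21 (1R,4E,6S,7R,8S,10S)-6-(acetyloxy)-4,10-dimethyl-7-(propan-2-yl)-11-oxabicyclo[8.1.0]undec-4-en-8-yl (2Z)-2-methylbut-2-enoate, via mixed anhydride 20 (not isolated)
Conditions: 19, 2,4,6-Cl3C6H2COCl, Et3N, PhMe, 23 °C; then 18, 75 °C
Reagents that add atoms: none
Why: Yamaguchi-type esterification through the preformed mixed anhydride, run without DMAP, acylates the hindered secondary alcohol with retention at C8 and without Z-to-E isomerisation of the angelate.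

**Step 13**
Reactants: 21 (1R,4E,6S,7R,8S,10S)-6-(acetyloxy)-4,10-dimethyl-7-(propan-2-yl)-11-oxabicyclo[8.1.0]undec-4-en-8-yl (2Z)-2-methylbut-2-enoate
Product: 22 (1R,4S,5S,6R,7R,8S,10S)-6-acetoxy-1,10:4,5-diepoxygermacran-8-yl (2Z)-2-methylbut-2-enoate (CNP0158257.1)
Conditions: m-CPBA, NaHCO3, CH2Cl2, 0 °C
Reagents that add atoms: 3-chloroperoxybenzoic acid, OOC(=O)c1cccc(Cl)c1
Why: Prilezhaev epoxidation of the only electron-rich alkene: H-6 eclipses the alkene to avoid A(1,3) strain with the 4-methyl group, the ring covers one face, and the peracid attacks the exposed face syn to the acetate to give the trans (4S,5S) oxirane, while the electron-poor angelate alkene does not react.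

**Compound list**
1 | 2-methylcyclopentane-1,3-dione | CC1C(=O)CCC1=O | starting material
2 | prop-2-enal (acrolein) | C=CC=O | starting material
3 | 3-(1-methyl-2,5-dioxocyclopentyl)propanal | CC1(CCC=O)C(=O)CCC1=O | intermediate
4 | 2-(but-3-en-1-yl)-2-methylcyclopentane-1,3-dione | CC1(CCC=C)C(=O)CCC1=O | intermediate
5 | 2-(but-3-en-1-yl)-2-methylcyclopent-4-ene-1,3-dione | CC1(CCC=C)C(=O)C=CC1=O | intermediate
6 | diisopropylzinc | CC(C)[Zn]C(C)C | starting material
7 | (2-methylprop-2-en-1-yl)magnesium chloride | CC(=C)C[Mg]Cl | starting material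
8 | isopropylzinc enolate, (2S,5S)-2-(but-3-en-1-yl)-2-methyl-5-(propan-2-yl)-3-{[(propan-2-yl)zincio]oxy}cyclopent-3-en-1-one | CC(C)[C@H]1C=C(O[Zn]C(C)C)[C@](C)(CCC=C)C1=O | intermediate
9 | (2R,3S,4R)-2-(but-3-en-1-yl)-3-hydroxy-2-methyl-3-(2-methylprop-2-en-1-yl)-4-(propan-2-yl)cyclopentan-1-one | CC(C)[C@H]1CC(=O)[C@](C)(CCC=C)[C@]1(O)CC(C)=C | intermediate
10 | (3R,3aS,8aR)-3a-hydroxy-5,8a-dimethyl-3-(propan-2-yl)-3,3a,4,7,8,8a-hexahydroazulen-1(2H)-one | CC(C)[C@H]1CC(=O)[C@]2(C)CCC=C(C)C[C@]12O | intermediate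
11 | (3R,3aS,5S,6R,8aR)-5,6-epoxy-3a-hydroxy-5,8a-dimethyl-3-(propan-2-yl)octahydroazulen-1(2H)-one | CC(C)[C@H]1CC(=O)[C@]2(C)CC[C@H]3O[C@@]3(C)C[C@]12O | intermediate
12 | dilithium salt of 11 (C1 enolate towards C2, 3a-alkoxide) | CC(C)[C@H]1C=C(O[Li])[C@]2(C)CC[C@H]3O[C@@]3(C)C[C@]12O[Li] | intermediate
13 | (2S,3R,3aS,5S,6R,8aR)-2-bromo-5,6-epoxy-3a-hydroxy-5,8a-dimethyl-3-(propan-2-yl)octahydroazulen-1(2H)-one | CC(C)[C@H]1[C@H](Br)C(=O)[C@]2(C)CC[C@H]3O[C@@]3(C)C[C@]12O | intermediate
14 | (2R,3S,3aS,5S,6R,8aR)-5,6-epoxy-3a-hydroxy-5,8a-dimethyl-1-oxo-3-(propan-2-yl)decahydroazulen-2-yl acetate | CC(C)[C@H]1[C@@H](OC(C)=O)C(=O)[C@]2(C)CC[C@H]3O[C@@]3(C)C[C@]12O | intermediate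
15 | (1S,2R,3S,3aS,5S,6R,8aS)-5,6-epoxy-1,3a-dihydroxy-5,8a-dimethyl-3-(propan-2-yl)decahydroazulen-2-yl acetate | CC(C)[C@H]1[C@@H](OC(C)=O)[C@@H](O)[C@]2(C)CC[C@H]3O[C@@]3(C)C[C@]12O | intermediate
16 | (1S,2R,3S,3aS,5S,6R,8aS)-5,6-epoxy-3a-hydroxy-5,8a-dimethyl-3-(propan-2-yl)-1-{[(trifluoromethyl)sulfonyl]oxy}decahydroazulen-2-yl acetate | CC(C)[C@H]1[C@@H](OC(C)=O)[C@@H](OS(=O)(=O)C(F)(F)F)[C@]2(C)CC[C@H]3O[C@@]3(C)C[C@]12O | intermediate
17 | (1R,4E,6S,7S,10S)-4,10-dimethyl-8-oxo-7-(propan-2-yl)-11-oxabicyclo[8.1.0]undec-4-en-6-yl acetate | O=C1C[C@]2(C)O[C@@H]2CC/C(C)=C/[C@H](OC(C)=O)[C@@H]1C(C)C | intermediate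
18 | (1R,4E,6S,7R,8S,10S)-8-hydroxy-4,10-dimethyl-7-(propan-2-yl)-11-oxabicyclo[8.1.0]undec-4-en-6-yl acetate | O[C@H]1C[C@]2(C)O[C@@H]2CC/C(C)=C/[C@H](OC(C)=O)[C@@H]1C(C)C | intermediate
19 | (2Z)-2-methylbut-2-enoic acid (angelic acid) | C/C=C(/C)C(=O)O | starting material
20 | (2Z)-2-methylbut-2-enoic 2,4,6-trichlorobenzoic anhydride | C/C=C(/C)C(=O)OC(=O)c1c(Cl)cc(Cl)cc1Cl | intermediate
21 | (1R,4E,6S,7R,8S,10S)-6-(acetyloxy)-4,10-dimethyl-7-(propan-2-yl)-11-oxabicyclo[8.1.0]undec-4-en-8-yl (2Z)-2-methylbut-2-enoate | C/C=C(/C)C(=O)O[C@H]1C[C@]2(C)O[C@@H]2CC/C(C)=C/[C@H](OC(C)=O)[C@@H]1C(C)C | intermediate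
22 | (1R,4S,5S,6R,7R,8S,10S)-6-acetoxy-1,10:4,5-diepoxygermacran-8-yl (2Z)-2-methylbut-2-enoate | C/C=C(/C)C(=O)O[C@H]1C[C@]2(C)O[C@@H]2CC[C@]2(C)O[C@H]2[C@H](OC(C)=O)[C@@H]1C(C)C | target

**Totals**
Total steps: 13. Longest linear sequence: 13 steps (1 → 22; compounds 2, 6, 7 and 19 enter as purchased partners).

**Three steps most likely to fail**

Step 4 (the proposed new method). The risks are incomplete masking by the zinc enolate (double addition or aldol) and modest facial selectivity at the carbinol. The fallback uses known chemistry, sets out from 5 and comes back at 9. The copper-catalysed conjugate addition of 6 is run alone and the enolate is trapped with Me3SiOTf, giving the isolable silyl enol ether (2S,5S)-2-(but-3-en-1-yl)-2-methyl-5-(propan-2-yl)-3-[(trimethylsilyl)oxy]cyclopent-3-en-1-one F1. Reagent 7 with CeCl3 (THF, −78 °C) then adds to the only free ketone to give (1S,2R,5S)-2-(but-3-en-1-yl)-2-methyl-1-(2-methylprop-2-en-1-yl)-5-(propan-2-yl)-3-[(trimethylsilyl)oxy]cyclopent-3-en-1-ol F2. Bu4NF/AcOH releases the ketone and gives 9.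

Step 10. The cyclopentyl triflate may not reach the antiperiplanar geometry quickly, so that elimination, substitution by pyridine or acid-induced transannular opening of the oxirane compete. The fallback sets out from 15 and comes back at 17, and it separates activation from fragmentation. MsCl/Et3N gives the stable mesylate (1S,2R,3S,3aS,5S,6R,8aS)-5,6-epoxy-3a-hydroxy-1-[(methanesulfonyl)oxy]-5,8a-dimethyl-3-(propan-2-yl)decahydroazulen-2-yl acetate F3. KN(SiMe3)2 (1.0 equiv, THF, −78 °C) then forms the tertiary potassium alkoxide, which fragments in the classical anionic Wharton mode; a cold AcOH quench protects the β-acetoxy ketone.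

Step 11. The conformational (peripheral-attack) bias of the ten-membered ketone may override the oxazaborolidine. The fallback sets out from 17 and comes back at 21, so that 18 and step 12 are bypassed. The ketone is reduced under whichever conditions give the other face cleanly ((S)-2-methyl-CBS-oxazaborolidine/catecholborane or NaBH4) to (1R,4E,6S,7R,8R,10S)-8-hydroxy-4,10-dimethyl-7-(propan-2-yl)-11-oxabicyclo[8.1.0]undec-4-en-6-yl acetate F4. Mitsunobu esterification of F4 with 19 (PPh3, DIAD, PhMe, 0 °C) installs the angelate with inversion to 8S.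

**Further compounds**
F1 | step 4 | (2S,5S)-2-(but-3-en-1-yl)-2-methyl-5-(propan-2-yl)-3-[(trimethylsilyl)oxy]cyclopent-3-en-1-one | CC(C)[C@H]1C=C(O[Si](C)(C)C)[C@](C)(CCC=C)C1=O
F2 | step 4 | (1S,2R,5S)-2-(but-3-en-1-yl)-2-methyl-1-(2-methylprop-2-en-1-yl)-5-(propan-2-yl)-3-[(trimethylsilyl)oxy]cyclopent-3-en-1-ol | CC(C)[C@H]1C=C(O[Si](C)(C)C)[C@](C)(CCC=C)[C@]1(O)CC(C)=C
F3 | step 10 | (1S,2R,3S,3aS,5S,6R,8aS)-5,6-epoxy-3a-hydroxy-1-[(methanesulfonyl)oxy]-5,8a-dimethyl-3-(propan-2-yl)decahydroazulen-2-yl acetate | CC(C)[C@H]1[C@@H](OC(C)=O)[C@@H](OS(C)(=O)=O)[C@]2(C)CC[C@H]3O[C@@]3(C)C[C@]12O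
F4 | step 11 | (1R,4E,6S,7R,8R,10S)-8-hydroxy-4,10-dimethyl-7-(propan-2-yl)-11-oxabicyclo[8.1.0]undec-4-en-6-yl acetate | O[C@@H]1C[C@]2(C)O[C@@H]2CC/C(C)=C/[C@H](OC(C)=O)[C@@H]1C(C)C
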